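**Retrosynthetic overview**
- The target is an all-trans 2-(arylmethyl)-5-aryl-oxolan-3-ol (ring C2 R, C3 S, C4 S, C5 S). Its benzylic CH2 is bonded to the central guaiacyl ring of an erythro (1R,2S) arylglycerol β-aryl ether. The last disconnection cuts this CH2–aryl bond together with the ring C2–O1 bond.
- Enabling feature: ring oxygen O1 and the exocyclic CH2 both sit on ring carbon C2. CH2–C2 is therefore a former terminal vinyl group, and O1 is the hydroxyl of the benzylic carbinol C5, placed to close a five-membered ring. The required 2,5-trans and 2,3-trans relationships are the ones syn-oxypalladation favours.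
- Key step: palladium-catalysed carboetherification of an acyclic γ-hydroxy alkene (fragment A) with an aryl bromide (fragment B). It forms the aryl–CH2 bond, closes the oxolane (the only ring made, formed last) and sets C2.
- Fragment A: Evans syn-aldol with acrolein, Weinreb amide, aryl ketone, CBS reduction. Fragment B: methyl (R)-glycerate, Mitsunobu etherification with inversion, Felkin–Anh-controlled aryl addition (erythro).
- Finish: global desilylation, then hydrogenolysis of the two phenolic benzyl ethers.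

Key step: step 12

Remark: TBS = tert-butyldimethylsilyl, Bn = benzyl. The six starting materials are taken as purchasable. The phenols are carried as benzyl ethers because aryl silyl ethers are at risk under NaOtBu.

**Fragment A (γ-hydroxy alkene)**

Step 1
Reactants: 1 3-[(TBS)oxy]propanoic acid; 2 (S)-4-benzyloxazolidin-2-one
Product: 4 (S)-4-benzyl-3-{3-[(TBS)oxy]propanoyl}oxazolidin-2-one, via mixed pivalic anhydride 3 (not isolated)
Conditions: PivCl, Et3N, THF, −20 °C; then LiCl, 2, −20 °C → rt
Reagents that add atoms: none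
Why: N-acylation of the oxazolidinone through the pivaloyl mixed anhydride with LiCl activation is a standard imide synthesis that leaves the silyl ether intact; no stereocentre is formed.

Step 2
Reactants: 4 (S)-4-benzyl-3-{3-[(TBS)oxy]propanoyl}oxazolidin-2-one; 5 acrolein
Product: 7 (S)-4-benzyl-3-[(2S,3R)-2-{[(TBS)oxy]methyl}-3-hydroxypent-4-enoyl]oxazolidin-2-one, via Z-dibutylboron enolate 6 (not isolated)
Conditions: n-Bu2BOTf, i-Pr2NEt, CH2Cl2, −78 → 0 °C; 5, −78 → 0 °C; pH 7 buffer, MeOH, 30% H2O2, 0 °C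
Reagents that add atoms: none
Why: Evans syn-aldol reaction, in which the Z-boron enolate adds 1,2 to acrolein through a Zimmerman–Traxler chair on the face opposite the auxiliary benzyl group, should set both new stereocentres (2S,3R) in the syn relationship.

Step 3
Reactants: 7 (S)-4-benzyl-3-[(2S,3R)-2-{[(TBS)oxy]methyl}-3-hydroxypent-4-enoyl]oxazolidin-2-one
Product: 8 (2S,3R)-2-{[(TBS)oxy]methyl}-3-hydroxy-N-methoxy-N-methylpent-4-enamide
Conditions: MeNHOMe·HCl, AlMe3, CH2Cl2, −20 → 0 °C; aq. potassium sodium tartrate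
Reagents that add atoms: N,O-dimethylhydroxylamine hydrochloride, CNOC.Cl
Why: Weinreb transamination of the aldol imide with the aluminium amide, assisted by the free β-hydroxyl, should remove the auxiliary without epimerisation.

Step 4
Reactants: 8 (2S,3R)-2-{[(TBS)oxy]methyl}-3-hydroxy-N-methoxy-N-methylpent-4-enamide
Product: 9 (2S,3R)-3-[(TBS)oxy]-2-{[(TBS)oxy]methyl}-N-methoxy-N-methylpent-4-enamide
Conditions: TBSOTf, 2,6-lutidine, CH2Cl2, −78 → 0 °C
Reagents that add atoms: tert-butyldimethylsilyl triflate (TBSOTf), CC(C)(C)[Si](C)(C)OS(=O)(=O)C(F)(F)F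
Why: Standard silylation of a secondary alcohol masks the allylic hydroxyl so that it can neither bind palladium nor be oxidised in the key step.

Step 5
Reactants: 9 (2S,3R)-3-[(TBS)oxy]-2-{[(TBS)oxy]methyl}-N-methoxy-N-methylpent-4-enamide; 10 1-(benzyloxy)-4-bromo-2-methoxybenzene
Product: 12 (2S,3R)-1-[4-(benzyloxy)-3-methoxyphenyl]-3-[(TBS)oxy]-2-{[(TBS)oxy]methyl}pent-4-en-1-one, via aryllithium 11 (not isolated)
Conditions: n-BuLi, THF, −78 °C; then 9, −78 → −30 °C; aq. NH4Cl
Reagents that add atoms: none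
Why: Weinreb ketone synthesis, in which bromine–lithium exchange is followed by addition to the amide to give a chelated tetrahedral intermediate that collapses only on quench, should avoid over-addition and α-epimerisation.

Step 6
Reactants: 12 (2S,3R)-1-[4-(benzyloxy)-3-methoxyphenyl]-3-[(TBS)oxy]-2-{[(TBS)oxy]methyl}pent-4-en-1-one
Product: 13 (1S,2R,3R)-1-[4-(benzyloxy)-3-methoxyphenyl]-3-[(TBS)oxy]-2-{[(TBS)oxy]methyl}pent-4-en-1-ol
Conditions: 1-methyl-3,3-diphenyltetrahydro-1H,3H-pyrrolo[1,2-c][1,3,2]oxazaborole [Me-CBS] (20 mol %; enantiomer chosen for the 1S carbinol), catecholborane, toluene, −78 → −40 °C; aq. NaHCO3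
Reagents that add atoms: none
Why: Corey–Bakshi–Shibata reduction using that catalyst enantiomer, with the aryl group as the large substituent, should give the (1S) carbinol, which is also the Felkin–Anh product of this α-branched ketone (matched case), and catecholborane should not hydroborate the vinyl group at low temperature.

**Fragment B (aryl bromide)**

Step 7
Reactants: 14 methyl (R)-2,3-dihydroxypropanoate
Product: 15 methyl (R)-3-[(TBS)oxy]-2-hydroxypropanoate
Conditions: TBSCl, imidazole, CH2Cl2, 0 °C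
Reagents that add atoms: tert-butyldimethylsilyl chloride (TBSCl), CC(C)(C)[Si](C)(C)Cl
Why: Selective silylation of the primary hydroxyl relies on the steric preference of TBSCl and leaves the stereocentre untouched.

Step 8
Reactants: 15 methyl (R)-3-[(TBS)oxy]-2-hydroxypropanoate; 16 4-bromo-2-methoxyphenol
Product: 17 methyl (S)-2-(4-bromo-2-methoxyphenoxy)-3-[(TBS)oxy]propanoate
Conditions: PPh3, DIAD, THF, 0 °C → rt
Reagents that add atoms: none
Why: Mitsunobu etherification of an α-hydroxy ester with a phenol is an SN2 displacement that should install the aryl ether with clean inversion (R to S).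

Step 9
Reactants: 17 methyl (S)-2-(4-bromo-2-methoxyphenoxy)-3-[(TBS)oxy]propanoate
Product: 18 (S)-2-(4-bromo-2-methoxyphenoxy)-3-[(TBS)oxy]propanal
Conditions: i-Bu2AlH, CH2Cl2, −78 °C; aq. potassium sodium tartrate
Reagents that add atoms: none
Why: Partial reduction of the α-alkoxy ester stops at the aluminium hemiacetal at −78 °C, and the aldehyde released on work-up is used at once to avoid epimerisation.

Step 10
Reactants: 10 1-(benzyloxy)-4-bromo-2-methoxybenzene; 18 (S)-2-(4-bromo-2-methoxyphenoxy)-3-[(TBS)oxy]propanal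
Product: 21 (1R,2S)-1-[4-(benzyloxy)-3-methoxyphenyl]-2-(4-bromo-2-methoxyphenoxy)-3-[(TBS)oxy]propan-1-ol, via arylmagnesium bromide 19 (not isolated), via aryltitanium triisopropoxide 20 (not isolated)
Conditions: Mg turnings, THF, 40 °C; ClTi(OiPr)3, −78 → −40 °C; then 18, −78 → −20 °C; aq. NH4Cl
Reagents that add atoms: none
Why: Magnesium insertion into 10 and transmetalation give a non-chelating aryltitanium reagent whose addition to the α-aryloxy aldehyde should follow the polar Felkin–Anh model (aryloxy group anti to the incoming aryl) and give the anti (erythro) alcohol, and the titanium reagent should not exchange with the aryl bromide of 18.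

Step 11
Reactants: 21 (1R,2S)-1-[4-(benzyloxy)-3-methoxyphenyl]-2-(4-bromo-2-methoxyphenoxy)-3-[(TBS)oxy]propan-1-ol
Product: 22 1-(benzyloxy)-4-[(1R,2S)-2-(4-bromo-2-methoxyphenoxy)-1,3-bis{[(TBS)oxy]}propyl]-2-methoxybenzene
Conditions: TBSOTf, 2,6-lutidine, CH2Cl2, −78 → 0 °C
Reagents that add atoms: tert-butyldimethylsilyl triflate (TBSOTf), CC(C)(C)[Si](C)(C)OS(=O)(=O)C(F)(F)F
Why: Standard silylation removes the last free hydroxyl of fragment B so that only the carbinol of fragment A can form a palladium alkoxide.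

**Union and endgame**

Step 12
Reactants: 13 (1S,2R,3R)-1-[4-(benzyloxy)-3-methoxyphenyl]-3-[(TBS)oxy]-2-{[(TBS)oxy]methyl}pent-4-en-1-ol; 22 1-(benzyloxy)-4-[(1R,2S)-2-(4-bromo-2-methoxyphenoxy)-1,3-bis{[(TBS)oxy]}propyl]-2-methoxybenzene
Product: 23 1-(benzyloxy)-4-[(1R,2S)-2-(4-{[(2R,3S,4R,5S)-5-[4-(benzyloxy)-3-methoxyphenyl]-3-[(TBS)oxy]-4-{[(TBS)oxy]methyl}oxolan-2-yl]methyl}-2-methoxyphenoxy)-1,3-bis{[(TBS)oxy]}propyl]-2-methoxybenzene
Conditions: Pd2(dba)3 (2.5 mol %), bis[2-(diphenylphosphino)phenyl] ether (DPEphos, 6 mol %), NaOtBu (2 equiv), THF, 65 °C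
Reagents that add atoms: none
Why: Oxidative addition of 22 to zerovalent palladium, exchange of bromide for the sodium alkoxide of 13 and syn-insertion of the terminal alkene into the Pd–O bond should give an (oxolan-2-yl)methyl–palladium–aryl species, and C(sp3)–C(sp2) reductive elimination then forms the aryl–CH2 bond. The closest known reaction type is the palladium-catalysed carboetherification of γ-hydroxy terminal alkenes with aryl bromides, which accepts electron-rich aryl bromides, secondary benzylic alcohols and silyl ethers. The oxolane closes in a 5-exo-trig mode by C–O bond formation at the internal alkene carbon. The new stereocentre (ring C2, R) is controlled by the cyclic insertion transition state, in which the C5 aryl group, the CH2OTBS group and the allylic OTBS group all sit pseudo-equatorial; C2 should therefore form trans to the C5 aryl group and trans to the C3 silyloxy group, the two relationships for which this reaction type is selective and which reinforce each other here. The step needs chemoselectivity for oxypalladation over β-hydride elimination of the palladium alkoxide and over Heck arylation, which the chelating bisphosphine and the strong base are chosen to secure, and it needs site selectivity for one hydroxyl, which is secured because the benzylic OH is the only free hydroxyl and is placed to form a five-membered ring.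

Step 13
Reactants: 23 the tetrakis-TBS bis-benzyl ether from step 12
Product: 24 (1R,2S)-1-[4-(benzyloxy)-3-methoxyphenyl]-2-(4-{[(2R,3S,4S,5S)-5-[4-(benzyloxy)-3-methoxyphenyl]-3-hydroxy-4-(hydroxymethyl)oxolan-2-yl]methyl}-2-methoxyphenoxy)propane-1,3-diol
Conditions: TBAF, AcOH, THF, 0 °C → rt
Reagents that add atoms: none
Why: Fluoride-mediated cleavage of the four silyl ethers, buffered with acetic acid, should free all alcohols without touching the benzyl ethers or the benzylic stereocentres.

Step 14
Reactants: 24 the bis-benzyl tetraol from step 13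
Product: 25 (1R,2S)-1-(4-hydroxy-3-methoxyphenyl)-2-(4-{[(2R,3S,4S,5S)-3-hydroxy-5-(4-hydroxy-3-methoxyphenyl)-4-(hydroxymethyl)oxolan-2-yl]methyl}-2-methoxyphenoxy)propane-1,3-diol
Conditions: H2 (1 atm), 10% Pd/C, EtOAc–MeOH, rt
Reagents that add atoms: none
Why: Hydrogenolysis of phenolic benzyl ethers under neutral conditions at atmospheric pressure should be much faster than cleavage of the benzylic C–O bonds of the oxolane and the benzylic alcohol, so the reaction is stopped once both benzyl groups are gone.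

**Compound list**
1 | 3-[(tert-butyldimethylsilyl)oxy]propanoic acid | OC(=O)CCO[Si](C)(C)C(C)(C)C | starting material
2 | (S)-4-benzyloxazolidin-2-one | O=C1OC[C@H](Cc2ccccc2)N1 | starting material
3 | 3-[(TBS)oxy]propanoic pivalic anhydride | CC(C)(C)C(=O)OC(=O)CCO[Si](C)(C)C(C)(C)C | intermediate
4 | (S)-4-benzyl-3-{3-[(TBS)oxy]propanoyl}oxazolidin-2-one | O=C1OC[C@H](Cc2ccccc2)N1C(=O)CCO[Si](C)(C)C(C)(C)C | intermediate
5 | acrolein | C=CC=O | starting material
6 | Z-dibutylboron enolate of 4 | CCCCB(CCCC)O/C(=C\CO[Si](C)(C)C(C)(C)C)N1C(=O)OC[C@@H]1Cc1ccccc1 | intermediate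
7 | (S)-4-benzyl-3-[(2S,3R)-2-{[(TBS)oxy]methyl}-3-hydroxypent-4-enoyl]oxazolidin-2-one | O=C1OC[C@H](Cc2ccccc2)N1C(=O)[C@@H](CO[Si](C)(C)C(C)(C)C)[C@H](O)C=C | intermediate
8 | (2S,3R)-2-{[(TBS)oxy]methyl}-3-hydroxy-N-methoxy-N-methylpent-4-enamide | CON(C)C(=O)[C@@H](CO[Si](C)(C)C(C)(C)C)[C@H](O)C=C | intermediate
9 | (2S,3R)-3-[(TBS)oxy]-2-{[(TBS)oxy]methyl}-N-methoxy-N-methylpent-4-enamide | CON(C)C(=O)[C@@H](CO[Si](C)(C)C(C)(C)C)[C@H](O[Si](C)(C)C(C)(C)C)C=C | intermediate
10 | 1-(benzyloxy)-4-bromo-2-methoxybenzene | COc1cc(Br)ccc1OCc1ccccc1 | starting material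
11 | [4-(benzyloxy)-3-methoxyphenyl]lithium | [Li]c1ccc(OCc2ccccc2)c(OC)c1 | intermediate
12 | (2S,3R)-1-[4-(benzyloxy)-3-methoxyphenyl]-3-[(TBS)oxy]-2-{[(TBS)oxy]methyl}pent-4-en-1-one | O=C(c1ccc(OCc2ccccc2)c(OC)c1)[C@@H](CO[Si](C)(C)C(C)(C)C)[C@H](O[Si](C)(C)C(C)(C)C)C=C | intermediate
13 | (1S,2R,3R)-1-[4-(benzyloxy)-3-methoxyphenyl]-3-[(TBS)oxy]-2-{[(TBS)oxy]methyl}pent-4-en-1-ol | O[C@H](c1ccc(OCc2ccccc2)c(OC)c1)[C@@H](CO[Si](C)(C)C(C)(C)C)[C@@H](C=C)O[Si](C)(C)C(C)(C)C | intermediate
14 | methyl (R)-2,3-dihydroxypropanoate | COC(=O)[C@H](O)CO | starting material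
15 | methyl (R)-3-[(TBS)oxy]-2-hydroxypropanoate | COC(=O)[C@H](O)CO[Si](C)(C)C(C)(C)C | intermediate
16 | 4-bromo-2-methoxyphenol | COc1cc(Br)ccc1O | starting material
17 | methyl (S)-2-(4-bromo-2-methoxyphenoxy)-3-[(TBS)oxy]propanoate | COC(=O)[C@H](CO[Si](C)(C)C(C)(C)C)Oc1ccc(Br)cc1OC | intermediate
18 | (S)-2-(4-bromo-2-methoxyphenoxy)-3-[(TBS)oxy]propanal | O=C[C@H](CO[Si](C)(C)C(C)(C)C)Oc1ccc(Br)cc1OC | intermediate
19 | [4-(benzyloxy)-3-methoxyphenyl]magnesium bromide | Br[Mg]c1ccc(OCc2ccccc2)c(OC)c1 | intermediate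
20 | [4-(benzyloxy)-3-methoxyphenyl]titanium triisopropoxide | CC(C)O[Ti](OC(C)C)(OC(C)C)c1ccc(OCc2ccccc2)c(OC)c1 | intermediate
21 | (1R,2S)-1-[4-(benzyloxy)-3-methoxyphenyl]-2-(4-bromo-2-methoxyphenoxy)-3-[(TBS)oxy]propan-1-ol | COc1cc([C@@H](O)[C@H](CO[Si](C)(C)C(C)(C)C)Oc2ccc(Br)cc2OC)ccc1OCc1ccccc1 | intermediate
22 | 1-(benzyloxy)-4-[(1R,2S)-2-(4-bromo-2-methoxyphenoxy)-1,3-bis{[(TBS)oxy]}propyl]-2-methoxybenzene | COc1cc([C@@H](O[Si](C)(C)C(C)(C)C)[C@H](CO[Si](C)(C)C(C)(C)C)Oc2ccc(Br)cc2OC)ccc1OCc1ccccc1 | intermediate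
23 | tetrakis-TBS bis-benzyl ether of the target, oxolane (2R,3S,4R,5S), side chain (1R,2S) | COc1cc([C@@H](O[Si](C)(C)C(C)(C)C)[C@H](CO[Si](C)(C)C(C)(C)C)Oc2ccc(C[C@H]3O[C@H](c4ccc(OCc5ccccc5)c(OC)c4)[C@@H](CO[Si](C)(C)C(C)(C)C)[C@@H]3O[Si](C)(C)C(C)(C)C)cc2OC)ccc1OCc1ccccc1 | intermediate
24 | bis-benzyl ether of the target, oxolane (2R,3S,4S,5S), side chain (1R,2S) | COc1cc([C@@H](O)[C@H](CO)Oc2ccc(C[C@H]3O[C@H](c4ccc(OCc5ccccc5)c(OC)c4)[C@@H](CO)[C@@H]3O)cc2OC)ccc1OCc1ccccc1 | intermediate
25 | (1R,2S)-1-(4-hydroxy-3-methoxyphenyl)-2-(4-{[(2R,3S,4S,5S)-3-hydroxy-5-(4-hydroxy-3-methoxyphenyl)-4-(hydroxymethyl)oxolan-2-yl]methyl}-2-methoxyphenoxy)propane-1,3-diol (CNP0123626.1) | COc1cc([C@@H](O)[C@H](CO)Oc2ccc(C[C@H]3O[C@H](c4ccc(O)c(OC)c4)[C@@H](CO)[C@@H]3O)cc2OC)ccc1O | target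

**Totals**
Total step count: 14. Longest linear sequence: 9 steps (steps 1–6, then 12, 13, 14). Fragment B takes 5 steps (7–11).

**Steps most likely to fail, with fallbacks**

Step 12 (key step). What may go wrong: β-hydride elimination from the palladium alkoxide of the hindered benzylic alcohol (net oxidation of 13 back to ketone 12 with reduction of 22), or Heck-type arylation or β-hydride elimination of the alkylpalladium intermediate before C–C reductive elimination. The fallback closes the ring first and makes the C–C bond second. It sets out from 13. A Mukaiyama aerobic oxidative cyclisation (Co(modp)2, that is cobalt bis(1-morpholinocarbamoyl-4,4-dimethylpentane-1,3-dionate), O2, t-BuOOH, i-PrOH, 55 °C) should close the oxolane with the 2,5-trans preference typical of this cyclisation and give the hydroxymethyl-oxolane F1. Treatment with I2, PPh3 and imidazole should convert it into the iodomethyl-oxolane F2. A nickel-catalysed reductive cross-electrophile coupling of F2 with aryl bromide 22 (NiI2, 4,4'-di-tert-butyl-2,2'-bipyridine, Mn powder, NaI, DMA, 60 °C) would then form the aryl–CH2 bond and come back to the route at 23. Manganese is chosen as the reductant because it should not insert directly into the C–I bond, which avoids reductive ring-opening of the β-alkoxy iodide.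

Step 10. What may go wrong: poor facial selectivity in the aryl transfer, because chelation through the 2-methoxyphenoxy oxygens competes with the polar Felkin–Anh pathway. The fallback sets the carbinol by chelation-controlled hydride delivery instead of by C–C bond formation. It sets out from 21, used as the mixture of C1 epimers delivered by step 10. Dess–Martin oxidation (NaHCO3, CH2Cl2, 0 °C) should converge both epimers to the aryl ketone F3 without epimerising the α-aryloxy centre. Reduction with Zn(BH4)2 (Et2O, −78 → −20 °C) should pass through the five-membered zinc chelate between the carbonyl and aryloxy oxygens, with hydride delivered to the face that carries the α-hydrogen, and should return to 21 as the (1R,2S) erythro isomer.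

Step 6. What may go wrong: slow or poorly face-selective hydride delivery to the hindered α-branched aryl ketone. The fallback uses hydroxyl-directed reduction and sets out from Weinreb amide 8, which still has the free allylic hydroxyl. Excess aryllithium 11 (THF, −78 °C) should give the β-hydroxy ketone F4. Evans–Saksena reduction (Me4NBH(OAc)3, MeCN–AcOH, −30 °C) delivers hydride intramolecularly and should give the anti-1,3-diol F5 with the (1S) carbinol. Site-selective monosilylation (TBSCl, imidazole, DMF, −20 °C) of the allylic hydroxyl, which is flanked by the small vinyl group and not by the aryl ring, would come back to the route at 13; a regioisomeric silyl ether would have to be separated.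

**Further compounds**
F1 | step 12 | [(2R,3S,4R,5S)-5-[4-(benzyloxy)-3-methoxyphenyl]-3-[(TBS)oxy]-4-{[(TBS)oxy]methyl}oxolan-2-yl]methanol | OC[C@H]1O[C@H](c2ccc(OCc3ccccc3)c(OC)c2)[C@@H](CO[Si](C)(C)C(C)(C)C)[C@@H]1O[Si](C)(C)C(C)(C)C
F2 | step 12 | (2S,3S,4R,5S)-5-[4-(benzyloxy)-3-methoxyphenyl]-3-[(TBS)oxy]-4-{[(TBS)oxy]methyl}-2-(iodomethyl)oxolane | IC[C@H]1O[C@H](c2ccc(OCc3ccccc3)c(OC)c2)[C@@H](CO[Si](C)(C)C(C)(C)C)[C@@H]1O[Si](C)(C)C(C)(C)C
F3 | step 10 | (S)-1-[4-(benzyloxy)-3-methoxyphenyl]-2-(4-bromo-2-methoxyphenoxy)-3-[(TBS)oxy]propan-1-one | COc1cc(C(=O)[C@H](CO[Si](C)(C)C(C)(C)C)Oc2ccc(Br)cc2OC)ccc1OCc1ccccc1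
F4 | step 6 | (2S,3R)-1-[4-(benzyloxy)-3-methoxyphenyl]-2-{[(TBS)oxy]methyl}-3-hydroxypent-4-en-1-one | O=C(c1ccc(OCc2ccccc2)c(OC)c1)[C@@H](CO[Si](C)(C)C(C)(C)C)[C@H](O)C=C
F5 | step 6 | (1S,2S,3R)-1-[4-(benzyloxy)-3-methoxyphenyl]-2-{[(TBS)oxy]methyl}pent-4-ene-1,3-diol | O[C@H](c1ccc(OCc2ccccc2)c(OC)c1)[C@@H](CO[Si](C)(C)C(C)(C)C)[C@@H](C=C)O
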